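**Retrosynthetic overview**

- The strategy rests on the 1,4-dioxane ring O1–C2(aryl)–C3(methyl)–O4, fused to a benzene ring that carries OMe at C5 (next to O4) and propenyl at C7. C2, C3 and the C3 methyl are the side chain of a syringyl propenylphenol; O1 and O4 are the two oxygens of a 3-methoxycatechol (an 8-O-4' neolignan pattern).
- C3–O4 and C2–O1 are cut together, giving (E)-4-propenyl-2,6-dimethoxyphenol and 5-allyl-3-methoxycatechol. In the forward direction one oxidation makes both bonds: radical C–O coupling, then closure of the quinone methide. The dioxane ring is the only ring formed.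
- The catechol carries allyl, not propenyl, through the coupling so that only one partner has a conjugated side chain. The allyl group is moved into conjugation afterwards.
- The catechol comes from o-vanillin (O-allylation, para-Claisen rearrangement, Dakin oxidation). The propenylphenol comes from 4-allyl-2,6-dimethoxyphenol by double-bond isomerisation.
- The coupling gives the trans racemate. The (2R,3R) enantiomer is taken at the end by chromatography on a chiral stationary phase.

Key step: step 5

Remark: the target is the trans (2R,3R) isomer; racemic compounds are written with this antipode drawn, and the absolute configuration of the collected enantiomer is to be confirmed by ECD or by X-ray analysis of a heavy-atom ester.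

**Route**

Step 1
Reactants: 1 2-hydroxy-3-methoxybenzaldehyde (o-vanillin); 2 allyl bromide
Product: 3 2-(allyloxy)-3-methoxybenzaldehyde
Conditions: K2CO3, acetone, reflux
Reagents that add atoms: allyl bromide (compound 2), C=CCBr
Why: Williamson ether synthesis, in which the phenoxide of 1 displaces bromide from the reactive allylic halide (SN2); no stereocentre is involved.

Step 2
Reactants: 3 2-(allyloxy)-3-methoxybenzaldehyde
Product: 6 5-allyl-2-hydroxy-3-methoxybenzaldehyde, via ortho-dienone 4 (not isolated), via para-dienone 5 (not isolated)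
Conditions: N,N-diethylaniline, 200 °C, Ar
Reagents that add atoms: none
Why: Aromatic para-Claisen rearrangement: both ortho positions of the allyl ether are substituted, so the first [3,3] shift gives a dienone that cannot enolise, a Cope [3,3] shift passes the allyl group to the para carbon, and tautomerisation restores the phenol; no stereocentre remains.

Step 3
Reactants: 6 5-allyl-2-hydroxy-3-methoxybenzaldehyde
Product: 8 5-allyl-3-methoxybenzene-1,2-diol, via aryl formate 7 (not isolated)
Conditions: 30% aq H2O2, NaOH, THF–H2O, 0 °C to rt, N2; then aq HCl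
Reagents that add atoms: hydrogen peroxide, OO
Why: Dakin oxidation: hydroperoxide adds to the aldehyde of the ortho-hydroxybenzaldehyde, aryl migration gives formate 7, and the base saponifies it; the isolated allyl double bond is inert to alkaline peroxide, and exclusion of air protects the catechol.

Step 4
Reactants: 9 4-allyl-2,6-dimethoxyphenol
Product: 10 (E)-2,6-dimethoxy-4-(prop-1-enyl)phenol
Conditions: RuHCl(CO)(PPh3)3 (cat.), toluene, 80 °C
Reagents that add atoms: none
Why: Ruthenium-hydride-catalysed olefin isomerisation (hydrometalation, then β-hydride elimination) moves the double bond into conjugation with the arene and should give mainly the E isomer under thermodynamic control; any Z isomer is tolerated because the alkene geometry is lost in the radical of step 5.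

Step 5
Reactants: 10 (E)-2,6-dimethoxy-4-(prop-1-enyl)phenol; 8 5-allyl-3-methoxybenzene-1,2-diol
Product: 14 rac-4-[(2R,3R)-7-allyl-5-methoxy-3-methyl-2,3-dihydro-1,4-benzodioxin-2-yl]-2,6-dimethoxyphenol (trans racemate; wanted antipode drawn), via phenoxyl radical 11 (not isolated), via semiquinone radical 12 (not isolated), via quinone methide 13 (not isolated)
Conditions: Ag2O (1.5 equiv), toluene–acetone 2:1, rt, dark, Ar; 10 added slowly to 8 (1.5 equiv)
Reagents that add atoms: none
Why: Ag2O takes a hydrogen atom from each phenol, giving radical 11, whose spin reaches the side-chain β-carbon, and semiquinone 12, whose most stabilised oxygen is the central one (para to allyl, flanked by OMe and OH); the two combine through C3–O4 bond formation to the para-quinone methide 13. The neighbouring free hydroxyl (O1) then adds to the methide carbon (C2) in a 6-exo-trig conjugate addition, which restores the aromatic syringyl ring and closes the 1,4-dioxane ring, the only ring formed. The closest known reaction type is the Ag2O- or peroxidase-mediated oxidative cross-coupling of 4-propenylphenols with catechols to 2-aryl-3-methyl-1,4-benzodioxanes. C3 is set in the radical combination without facial bias, hence a racemate, and C2 is set relative to C3 in the ring closure, which is reversible through 13 and should therefore favour the trans isomer with aryl and methyl both equatorial. The step needs cross-coupling over homo-coupling and O4–C3 over O1–C3 connectivity: the first is helped by the two ortho-methoxy groups of 10 (no coupling at ring carbons), by the non-conjugated allyl chain of 8 (no side-chain radical site) and by keeping 10 dilute against an excess of 8, the second by the greater stabilisation of the central oxygen radical. The minor cis isomer and dimers of 10 are to be removed by chromatography, and the trans assignment is to be checked through the H2–H3 coupling constant.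

Step 6
Reactants: 14 rac-4-[(2R,3R)-7-allyl-5-methoxy-3-methyl-2,3-dihydro-1,4-benzodioxin-2-yl]-2,6-dimethoxyphenol
Product: 15 rac-2,6-dimethoxy-4-[(2R,3R)-5-methoxy-3-methyl-7-[(E)-prop-1-enyl]-2,3-dihydro-1,4-benzodioxin-2-yl]phenol (trans racemate; wanted antipode drawn)
Conditions: RuHCl(CO)(PPh3)3 (cat.), toluene, 80 °C
Reagents that add atoms: none
Why: The same ruthenium-hydride olefin isomerisation as in step 4, driven by conjugation with ring A and E-selective under thermodynamic control; the neutral conditions leave the phenol, the dioxane ring and both stereocentres untouched.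

Step 7
Reactants: 15 rac-2,6-dimethoxy-4-[(2R,3R)-5-methoxy-3-methyl-7-[(E)-prop-1-enyl]-2,3-dihydro-1,4-benzodioxin-2-yl]phenol
Product: 16 2,6-dimethoxy-4-[(2R,3R)-5-methoxy-3-methyl-7-[(E)-prop-1-enyl]-2,3-dihydro-1,4-benzodioxin-2-yl]phenol (target; single enantiomer)
Conditions: preparative SFC, amylose tris(3,5-dimethylphenylcarbamate) stationary phase (Chiralpak AD-H), CO2–MeOH, 35 °C
Reagents that add atoms: none
Why: Resolution of a racemate by chromatography on a chiral stationary phase: the free phenol (hydrogen bonding) and the two aryl groups (π-stacking) should give the enantiomers different affinities for the carbamate selector, no stereocentre is formed or touched, and the (2R,3R) fraction is collected, which at the same time removes traces of the Z-alkene.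

**Compound list**

1 | 2-hydroxy-3-methoxybenzaldehyde (o-vanillin) | COc1cccc(C=O)c1O | starting material
2 | allyl bromide | C=CCBr | starting material
3 | 2-(allyloxy)-3-methoxybenzaldehyde | C=CCOc1c(C=O)cccc1OC | intermediate
4 | ortho-dienone, 6-allyl-2-formyl-6-methoxycyclohexa-2,4-dien-1-one (racemic, not isolated) | C=CCC1(OC)C=CC=C(C=O)C1=O | intermediate
5 | para-dienone, 4-allyl-2-formyl-6-methoxycyclohexa-2,5-dien-1-one (racemic, not isolated) | C=CCC1C=C(C=O)C(=O)C(OC)=C1 | intermediate
6 | 5-allyl-2-hydroxy-3-methoxybenzaldehyde | C=CCc1cc(C=O)c(O)c(OC)c1 | intermediate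
7 | 5-allyl-2-hydroxy-3-methoxyphenyl formate (not isolated) | C=CCc1cc(OC=O)c(O)c(OC)c1 | intermediate
8 | 5-allyl-3-methoxybenzene-1,2-diol | C=CCc1cc(O)c(O)c(OC)c1 | intermediate
9 | 4-allyl-2,6-dimethoxyphenol | C=CCc1cc(OC)c(O)c(OC)c1 | starting material
10 | (E)-2,6-dimethoxy-4-(prop-1-enyl)phenol | C/C=C/c1cc(OC)c(O)c(OC)c1 | intermediate
11 | phenoxyl radical of 10 (not isolated) | C/C=C/c1cc(OC)c([O])c(OC)c1 | intermediate
12 | semiquinone radical of 8, radical at the central oxygen (not isolated) | C=CCc1cc(O)c([O])c(OC)c1 | intermediate
13 | quinone methide, 4-[2-(4-allyl-2-hydroxy-6-methoxyphenoxy)propylidene]-2,6-dimethoxycyclohexa-2,5-dien-1-one (racemic, one antipode drawn, not isolated) | O=C1C(OC)=CC(=C[C@@H](C)Oc2c(O)cc(CC=C)cc2OC)C=C1OC | intermediate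
14 | rac-4-[(2R,3R)-7-allyl-5-methoxy-3-methyl-2,3-dihydro-1,4-benzodioxin-2-yl]-2,6-dimethoxyphenol (trans racemate, one antipode drawn) | C=CCc1cc(OC)c2c(c1)O[C@H](c1cc(OC)c(O)c(OC)c1)[C@@H](C)O2 | intermediate
15 | rac-2,6-dimethoxy-4-[(2R,3R)-5-methoxy-3-methyl-7-[(E)-prop-1-enyl]-2,3-dihydro-1,4-benzodioxin-2-yl]phenol (trans racemate, one antipode drawn) | C/C=C/c1cc(OC)c2c(c1)O[C@H](c1cc(OC)c(O)c(OC)c1)[C@@H](C)O2 | intermediate
16 | 2,6-dimethoxy-4-[(2R,3R)-5-methoxy-3-methyl-7-[(E)-prop-1-enyl]-2,3-dihydro-1,4-benzodioxin-2-yl]phenol, single enantiomer | C/C=C/c1cc(OC)c2c(c1)O[C@H](c1cc(OC)c(O)c(OC)c1)[C@@H](C)O2 | target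

**Step count**

Total: 7 steps. Longest linear sequence: 6 steps (steps 1, 2, 3, 5, 6, 7).

**Steps most likely to fail**

Step 5. Homo-coupling of radical 11 or over-oxidation of the catechol may outrun the cross-coupling, or bond formation through the outer catechol oxygen may give the regioisomeric ring. The fallback makes the two C–O bonds one after the other by ionic chemistry and tells the two oxygens apart through the aldehyde of 6. It sets out from 10 and 6 and comes back at 14.
- Phenol 10 is acetylated (Ac2O, pyridine) to (E)-2,6-dimethoxy-4-(prop-1-enyl)phenyl acetate F1.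
- NBS in aqueous THF at 0 °C, with water opening the bromonium ion at the benzylic carbon, gives the bromohydrin 4-(2-bromo-1-hydroxypropyl)-2,6-dimethoxyphenyl acetate F2.
- Dess–Martin periodinane oxidises this to the α-bromo ketone 4-(2-bromopropanoyl)-2,6-dimethoxyphenyl acetate F3.
- The phenoxide of 6 (K2CO3, acetone) displaces the bromide by SN2, so that the future O4 sits on the methyl-bearing carbon, giving the aryloxy ketone 4-[2-(4-allyl-2-formyl-6-methoxyphenoxy)propanoyl]-2,6-dimethoxyphenyl acetate F4.
- mCPBA (CH2Cl2, 0 °C) converts the electron-rich aldehyde, well before the monosubstituted alkene, into the aryl formate 4-[2-(4-allyl-2-formyloxy-6-methoxyphenoxy)propanoyl]-2,6-dimethoxyphenyl acetate F5 (Baeyer–Villiger oxidation).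
- K2CO3 in MeOH removes formate and acetate and gives the diphenol ketone 2-(4-allyl-2-hydroxy-6-methoxyphenoxy)-1-(4-hydroxy-3,5-dimethoxyphenyl)propan-1-one F6.
- NaBH4 in MeOH reduces the ketone to the benzylic alcohol 4-[2-(4-allyl-2-hydroxy-6-methoxyphenoxy)-1-hydroxypropyl]-2,6-dimethoxyphenol F7.
- A catalytic amount of TsOH in CH2Cl2 ionises the para-hydroxybenzylic alcohol to the same quinone methide 13, which should close under thermodynamic control to the trans-benzodioxane 14.

Step 7. Discrimination of the enantiomers on the stationary phase may be too small at preparative loading. The fallback resolves through covalent diastereomers; it sets out from 15 and comes back at 16.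
- Racemate 15 is acylated at the phenol with (1S)-(−)-camphanic chloride (Et3N, DMAP, CH2Cl2).
- This gives the (2R,3R)-benzodioxanyl (1S,4R)-camphanate F8 and the (2S,3S)-benzodioxanyl (1S,4R)-camphanate F9, which are separated by crystallisation or chromatography on silica.
- F8 is cleaved with LiOH in THF–water at 0 °C to 16. The contact with base is kept short and cold, so that the phenoxide does not open the dioxane ring to the quinone methide.

Step 2. At the temperature that the double sigmatropic shift needs, the formyl group may be lost from an ortho-dienone, or the aldehyde may decompose. The fallback makes catechol 8 without a rearrangement; it sets out from starting material 9 and comes back at 8, so that steps 1 to 3 fall away.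
- 2-Iodoxybenzoic acid (stabilised formulation, THF, rt) delivers oxygen to a methoxy-bearing ortho carbon of 9 and expels methanol (oxygenative demethylation of a 2-methoxyphenol), giving the ortho-quinone 5-allyl-3-methoxycyclohexa-3,5-diene-1,2-dione F10.
- F10 is reduced in the same flask with aqueous Na2S2O4 to 8.

**Further compounds**

F1 | step 5 | (E)-2,6-dimethoxy-4-(prop-1-enyl)phenyl acetate | C/C=C/c1cc(OC)c(OC(C)=O)c(OC)c1
F2 | step 5 | 4-[(1R,2S)-2-bromo-1-hydroxypropyl]-2,6-dimethoxyphenyl acetate (racemic anti adduct, one antipode drawn) | C[C@H](Br)[C@H](O)c1cc(OC)c(OC(C)=O)c(OC)c1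
F3 | step 5 | 4-(2-bromopropanoyl)-2,6-dimethoxyphenyl acetate (racemic) | CC(Br)C(=O)c1cc(OC)c(OC(C)=O)c(OC)c1
F4 | step 5 | 4-[2-(4-allyl-2-formyl-6-methoxyphenoxy)propanoyl]-2,6-dimethoxyphenyl acetate (racemic) | CC(Oc1c(C=O)cc(CC=C)cc1OC)C(=O)c1cc(OC)c(OC(C)=O)c(OC)c1
F5 | step 5 | 4-[2-(4-allyl-2-formyloxy-6-methoxyphenoxy)propanoyl]-2,6-dimethoxyphenyl acetate (racemic) | CC(Oc1c(OC=O)cc(CC=C)cc1OC)C(=O)c1cc(OC)c(OC(C)=O)c(OC)c1
F6 | step 5 | 2-(4-allyl-2-hydroxy-6-methoxyphenoxy)-1-(4-hydroxy-3,5-dimethoxyphenyl)propan-1-one (racemic) | CC(Oc1c(O)cc(CC=C)cc1OC)C(=O)c1cc(OC)c(O)c(OC)c1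
F7 | step 5 | 4-[2-(4-allyl-2-hydroxy-6-methoxyphenoxy)-1-hydroxypropyl]-2,6-dimethoxyphenol (racemic mixture of diastereomers) | CC(Oc1c(O)cc(CC=C)cc1OC)C(O)c1cc(OC)c(O)c(OC)c1
F8 | step 7 | 2,6-dimethoxy-4-[(2R,3R)-5-methoxy-3-methyl-7-[(E)-prop-1-enyl]-2,3-dihydro-1,4-benzodioxin-2-yl]phenyl (1S,4R)-4,7,7-trimethyl-3-oxo-2-oxabicyclo[2.2.1]heptane-1-carboxylate | C/C=C/c1cc(OC)c2c(c1)O[C@H](c1cc(OC)c(OC(=O)[C@@]34CC[C@@](C)(C(=O)O3)C4(C)C)c(OC)c1)[C@@H](C)O2
F9 | step 7 | 2,6-dimethoxy-4-[(2S,3S)-5-methoxy-3-methyl-7-[(E)-prop-1-enyl]-2,3-dihydro-1,4-benzodioxin-2-yl]phenyl (1S,4R)-4,7,7-trimethyl-3-oxo-2-oxabicyclo[2.2.1]heptane-1-carboxylate | C/C=C/c1cc(OC)c2c(c1)O[C@@H](c1cc(OC)c(OC(=O)[C@@]34CC[C@@](C)(C(=O)O3)C4(C)C)c(OC)c1)[C@H](C)O2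
F10 | step 2 | 5-allyl-3-methoxycyclohexa-3,5-diene-1,2-dione | C=CCC1=CC(=O)C(=O)C(OC)=C1
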